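**Retrosynthetic overview**

1. The three MOM ethers come off last. Before that, C3 (the only stereocentre, an enolisable α-aryl ketone carbon of ring C) is set on the racemic ketone by asymmetric transfer hydrogenation under dynamic kinetic resolution to the cis-(3S,4S)-alcohol, followed by re-oxidation at C4.
2. Ring C, the only ring to be made, is assembled in one operation from a ring-A aryne (triple bond C4a≡C8a) and a ring-B 2-arylacrylic acid. A carboxylate oxygen becomes O1 and forges the aryl ether bond O1–C8a, the acyl carbon C4 moves to C4a, and the C8a phenoxide closes the ring at C2.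
3. Enabling feature: in ring A the ether carbon C8a and the acyl carbon C4a are ortho neighbours, with C4a flanked by the C5 oxygen and C8a by C8–H. A 3-alkoxy aryne therefore takes oxygen at C8a and carbon at C4a, and the C5/C7-dioxy-C6-prenyl pattern makes the aryne precursor derivable from a symmetric phenol.
4. Aryne precursor: resorcinol, bis-MOM ether, C2 lithiation/prenylation, iridium C–H borylation/oxidation at the unhindered C–H, ortho-bromination, retro-Brook/triflation. Acid: 4-bromo-3-methoxyphenol, MOM ether, lithiation/prenylation, bromination, glyoxylate, Wittig methylenation, saponification.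
5. Order of ring formation: rings A and B are bought as benzenes; ring C is formed in the key step.

Key step: step 12

Remark: by CIP analysis of the given SMILES the stereocentre C3 is (S); the descriptor stays (S) in the MOM-protected ketone and alcohol because the order C4 > C2 > aryl > H does not change.

**Route**

Step 1
Reactants: 1 resorcinol
Product: 2 1,3-bis(methoxymethoxy)benzene
Conditions: NaH, DMF, 0 °C; MOMCl, 0 °C → rt
Reagents that add atoms: chloromethyl methyl ether, COCCl
Why: Williamson-type O-alkylation of both phenoxides gives the bis-MOM ether, whose acetal groups later direct lithiation and tolerate fluoride.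

Step 2
Reactants: 2 1,3-bis(methoxymethoxy)benzene
Product: 4 1,3-bis(methoxymethoxy)-2-(3-methylbut-2-en-1-yl)benzene, via aryllithium 3 (not isolated)
Conditions: n-BuLi, THF, 0 °C; CuI (10 mol %), prenyl bromide, −78 °C → rt
Reagents that add atoms: 1-bromo-3-methylbut-2-ene (prenyl bromide), CC(C)=CCBr
Why: Directed ortho-metalation occurs at the carbon between the two MOM ethers, and copper-assisted SN2 allylation should give the linear prenyl arene.

Step 3
Reactants: 4 1,3-bis(methoxymethoxy)-2-(3-methylbut-2-en-1-yl)benzene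
Product: 6 3,5-bis(methoxymethoxy)-4-(3-methylbut-2-en-1-yl)phenol, via pinacol boronate 5 (not isolated)
Conditions: [Ir(cod)(OMe)]2 (1.5 mol %), dtbpy (3 mol %), B2pin2, THF, 80 °C; then 30% aq H2O2, aq NaOH, 0 °C
Reagents that add atoms: hydrogen peroxide, OO
Why: Iridium-catalysed aromatic C–H borylation is sterically governed and should occur only at the C–H flanked by two hydrogens (the future C8a), and basic peroxide oxidation of the C–B bond gives the phenol without touching the trisubstituted alkene.

Step 4
Reactants: 6 3,5-bis(methoxymethoxy)-4-(3-methylbut-2-en-1-yl)phenol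
Product: 7 2-bromo-3,5-bis(methoxymethoxy)-4-(3-methylbut-2-en-1-yl)phenol
Conditions: NBS (1.0 equiv), i-Pr2NH (10 mol %), CH2Cl2, −78 → 0 °C
Reagents that add atoms: N-bromosuccinimide, O=C1CCC(=O)N1Br
Why: Amine-catalysed electrophilic ortho-bromination of the phenol should give one monobromide, since the two ortho sites are equivalent, the para site is blocked and the arene is far more nucleophilic than the prenyl alkene.

Step 5
Reactants: 7 2-bromo-3,5-bis(methoxymethoxy)-4-(3-methylbut-2-en-1-yl)phenol
Product: 10 3,5-bis(methoxymethoxy)-4-(3-methylbut-2-en-1-yl)-2-(trimethylsilyl)phenyl trifluoromethanesulfonate, via silyl ether 8 (not isolated), via lithium phenoxide 9 (not isolated)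
Conditions: HMDS, THF, reflux, then evaporation; n-BuLi, THF, −78 °C; Tf2O, −78 °C
Reagents that add atoms: hexamethyldisilazane, C[Si](C)(C)N[Si](C)(C)C; trifluoromethanesulfonic anhydride, O=S(=O)(OS(=O)(=O)C(F)(F)F)C(F)(F)F
Why: O-silylation, bromine–lithium exchange and retro-Brook (1,3 O→C) silyl migration place Me3Si on the future C4a, and O-triflation of the phenoxide gives the o-silylaryl triflate by the standard aryne-precursor sequence.

Step 6
Reactants: 11 4-bromo-3-methoxyphenol
Product: 12 1-bromo-2-methoxy-4-(methoxymethoxy)benzene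
Conditions: NaH, DMF, 0 °C; MOMCl, 0 °C → rt
Reagents that add atoms: chloromethyl methyl ether, COCCl
Why: Williamson-type O-alkylation masks the future 2'-OH as a MOM ether that survives organolithium and fluoride steps.

Step 7
Reactants: 12 1-bromo-2-methoxy-4-(methoxymethoxy)benzene
Product: 14 2-methoxy-4-(methoxymethoxy)-1-(3-methylbut-2-en-1-yl)benzene, via aryllithium 13 (not isolated)
Conditions: n-BuLi, THF, −78 °C; CuI (10 mol %), prenyl bromide, −78 °C → rt
Reagents that add atoms: 1-bromo-3-methylbut-2-ene (prenyl bromide), CC(C)=CCBr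
Why: Bromine–lithium exchange followed by copper-assisted SN2 allylation installs the 5'-prenyl group ortho to the methoxy group.

Step 8
Reactants: 14 2-methoxy-4-(methoxymethoxy)-1-(3-methylbut-2-en-1-yl)benzene
Product: 15 1-bromo-4-methoxy-2-(methoxymethoxy)-5-(3-methylbut-2-en-1-yl)benzene
Conditions: NBS (1.0 equiv), MeCN, −20 → 0 °C, dark
Reagents that add atoms: N-bromosuccinimide, O=C1CCC(=O)N1Br
Why: Electrophilic aromatic bromination should go to the position para to OMe and ortho to OMOM (the future C1'), the site between the two oxygens being more hindered and the alkene less nucleophilic than the resorcinol-type ring.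

Step 9
Reactants: 15 1-bromo-4-methoxy-2-(methoxymethoxy)-5-(3-methylbut-2-en-1-yl)benzene
Product: 17 ethyl 2-[4-methoxy-2-(methoxymethoxy)-5-(3-methylbut-2-en-1-yl)phenyl]-2-oxoacetate, via aryllithium 16 (not isolated)
Conditions: n-BuLi, THF, −78 °C; cannulation into diethyl oxalate (3 equiv), THF, −78 °C; AcOH quench
Reagents that add atoms: diethyl oxalate, CCOC(=O)C(=O)OCC
Why: Bromine–lithium exchange and inverse addition to excess oxalate give the aryl glyoxylate, the tetrahedral adduct protecting the ketone from a second addition.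

Step 10
Reactants: 17 ethyl 2-[4-methoxy-2-(methoxymethoxy)-5-(3-methylbut-2-en-1-yl)phenyl]-2-oxoacetate
Product: 18 ethyl 2-[4-methoxy-2-(methoxymethoxy)-5-(3-methylbut-2-en-1-yl)phenyl]prop-2-enoate
Conditions: Ph3PCH3Br, KOt-Bu, THF, 0 °C → rt
Reagents that add atoms: methyltriphenylphosphonium bromide, C[P+](c1ccccc1)(c1ccccc1)c1ccccc1.[Br-]
Why: Wittig methylenation of the activated α-keto ester carbonyl gives the 2-arylacrylate and thereby the future C2.

Step 11
Reactants: 18 ethyl 2-[4-methoxy-2-(methoxymethoxy)-5-(3-methylbut-2-en-1-yl)phenyl]prop-2-enoate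
Product: 19 2-[4-methoxy-2-(methoxymethoxy)-5-(3-methylbut-2-en-1-yl)phenyl]prop-2-enoic acid
Conditions: LiOH, THF/H2O, rt; 1 M HCl to pH 4 at 0 °C
Reagents that add atoms: lithium hydroxide, [Li+].[OH-]
Why: Saponification frees the acid, and brief cold acidification to pH 4 should spare the MOM acetals.

Step 12
Reactants: 10 3,5-bis(methoxymethoxy)-4-(3-methylbut-2-en-1-yl)-2-(trimethylsilyl)phenyl trifluoromethanesulfonate; 19 2-[4-methoxy-2-(methoxymethoxy)-5-(3-methylbut-2-en-1-yl)phenyl]prop-2-enoic acid
Product: 22 racemic 5,7-bis(methoxymethoxy)-3-[4-methoxy-2-(methoxymethoxy)-5-(3-methylbut-2-en-1-yl)phenyl]-6-(3-methylbut-2-en-1-yl)chroman-4-one, via aryne 20 (not isolated), via cesium phenoxide enone 21 (not isolated)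
Conditions: 19 (1.2 equiv), CsF (4 equiv), THF, sealed tube, 125 °C
Reagents that add atoms: none
Why: Fluoride removes the silyl group of 10 and triflate leaves to give aryne 20; the cesium carboxylate of 19 adds through oxygen to C8a (this makes the aryl ether bond O1–C8a), and the C4a aryl anion attacks the ester carbonyl through a four-membered oxetanolate so that the acyl group ends on C4a and the C8a phenoxide 21 is released. The closest known reaction type is the fluoride-mediated coupling of o-silylaryl triflates with acrylic acids, which gives 4-chromanones through o-hydroxyaryl vinyl ketones. Ring C is closed by 6-endo-trig oxa-Michael addition of the O1 phenoxide to C2 of the α-aryl enone, driven by formation of the aryl-stabilised enolate. C3 arises by unselective protonation of that enolate, so 22 is racemic by design and the configuration is set in step 13. The selectivity needed is regiochemical (oxygen at C8a, acyl at C4a): the C5 OMOM group beside C4a polarises the triple bond so that the nucleophile enters at the distal carbon C8a and the charge develops at C4a ortho to oxygen, while C8 carries only hydrogen. Protonation of the C4a anion before acyl transfer (aryl ester formation) is the main competitor and should be disfavoured in hot aprotic THF.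

Step 13
Reactants: 22 racemic 5,7-bis(methoxymethoxy)-3-[4-methoxy-2-(methoxymethoxy)-5-(3-methylbut-2-en-1-yl)phenyl]-6-(3-methylbut-2-en-1-yl)chroman-4-one
Product: 23 (3S,4S)-5,7-bis(methoxymethoxy)-3-[4-methoxy-2-(methoxymethoxy)-5-(3-methylbut-2-en-1-yl)phenyl]-6-(3-methylbut-2-en-1-yl)chroman-4-ol
Conditions: RuCl[(S,S)-TsDPEN](p-cymene) (5 mol %), HCO2H/Et3N (1:1), EtOAc, 40 °C
Reagents that add atoms: none
Why: Noyori-type asymmetric transfer hydrogenation under dynamic kinetic resolution: Et3N racemises C3 through the enol faster than hydride transfer, the (S,S)-catalyst should deliver hydride to the aryl ketone in the sense that gives (4S) and anti to the C3 aryl group, so both enantiomers should funnel into the cis-(3S,4S)-alcohol, in which C3 is no longer enolisable.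

Step 14
Reactants: 23 (3S,4S)-5,7-bis(methoxymethoxy)-3-[4-methoxy-2-(methoxymethoxy)-5-(3-methylbut-2-en-1-yl)phenyl]-6-(3-methylbut-2-en-1-yl)chroman-4-ol
Product: 24 (3S)-5,7-bis(methoxymethoxy)-3-[4-methoxy-2-(methoxymethoxy)-5-(3-methylbut-2-en-1-yl)phenyl]-6-(3-methylbut-2-en-1-yl)chroman-4-one
Conditions: Dess–Martin periodinane, CH2Cl2, 0 °C → rt
Reagents that add atoms: none
Why: Dess–Martin oxidation of the benzylic alcohol under neutral, non-enolising conditions restores the C4 ketone while the (S) centre at C3 set in step 13 should be retained.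

Step 15
Reactants: 24 (3S)-5,7-bis(methoxymethoxy)-3-[4-methoxy-2-(methoxymethoxy)-5-(3-methylbut-2-en-1-yl)phenyl]-6-(3-methylbut-2-en-1-yl)chroman-4-one
Product: 25 (3S)-5,7-dihydroxy-3-[2-hydroxy-4-methoxy-5-(3-methylbut-2-en-1-yl)phenyl]-6-(3-methylbut-2-en-1-yl)chroman-4-one
Conditions: 3 M HCl in MeOH, rt
Reagents that add atoms: none
Why: Acid-catalysed methanolysis of the three MOM acetals (transferred to methanol as dimethoxymethane) under mild conditions should free the phenols without appreciable enolisation at C3 or cyclisation of the prenyl groups.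

**Compound list**

1 | resorcinol | Oc1cccc(O)c1 | starting material
2 | 1,3-bis(methoxymethoxy)benzene | COCOc1cccc(OCOC)c1 | intermediate
3 | [2,6-bis(methoxymethoxy)phenyl]lithium | [Li]c1c(OCOC)cccc1OCOC | intermediate
4 | 1,3-bis(methoxymethoxy)-2-(3-methylbut-2-en-1-yl)benzene | COCOc1cccc(OCOC)c1CC=C(C)C | intermediate
5 | 2-[3,5-bis(methoxymethoxy)-4-(3-methylbut-2-en-1-yl)phenyl]-4,4,5,5-tetramethyl-1,3,2-dioxaborolane | COCOc1cc(B2OC(C)(C)C(C)(C)O2)cc(OCOC)c1CC=C(C)C | intermediate
6 | 3,5-bis(methoxymethoxy)-4-(3-methylbut-2-en-1-yl)phenol | COCOc1cc(O)cc(OCOC)c1CC=C(C)C | intermediate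
7 | 2-bromo-3,5-bis(methoxymethoxy)-4-(3-methylbut-2-en-1-yl)phenol | COCOc1cc(O)c(Br)c(OCOC)c1CC=C(C)C | intermediate
8 | [2-bromo-3,5-bis(methoxymethoxy)-4-(3-methylbut-2-en-1-yl)phenoxy]trimethylsilane | COCOc1cc(O[Si](C)(C)C)c(Br)c(OCOC)c1CC=C(C)C | intermediate
9 | lithium 3,5-bis(methoxymethoxy)-4-(3-methylbut-2-en-1-yl)-2-(trimethylsilyl)phenolate | [Li+].[O-]c1cc(OCOC)c(CC=C(C)C)c(OCOC)c1[Si](C)(C)C | intermediate
10 | 3,5-bis(methoxymethoxy)-4-(3-methylbut-2-en-1-yl)-2-(trimethylsilyl)phenyl trifluoromethanesulfonate | COCOc1cc(OS(=O)(=O)C(F)(F)F)c([Si](C)(C)C)c(OCOC)c1CC=C(C)C | intermediate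
11 | 4-bromo-3-methoxyphenol | COc1cc(O)ccc1Br | starting material
12 | 1-bromo-2-methoxy-4-(methoxymethoxy)benzene | COCOc1ccc(Br)c(OC)c1 | intermediate
13 | [2-methoxy-4-(methoxymethoxy)phenyl]lithium | [Li]c1ccc(OCOC)cc1OC | intermediate
14 | 2-methoxy-4-(methoxymethoxy)-1-(3-methylbut-2-en-1-yl)benzene | COCOc1ccc(CC=C(C)C)c(OC)c1 | intermediate
15 | 1-bromo-4-methoxy-2-(methoxymethoxy)-5-(3-methylbut-2-en-1-yl)benzene | COCOc1cc(OC)c(CC=C(C)C)cc1Br | intermediate
16 | [4-methoxy-2-(methoxymethoxy)-5-(3-methylbut-2-en-1-yl)phenyl]lithium | [Li]c1cc(CC=C(C)C)c(OC)cc1OCOC | intermediate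
17 | ethyl 2-[4-methoxy-2-(methoxymethoxy)-5-(3-methylbut-2-en-1-yl)phenyl]-2-oxoacetate | CCOC(=O)C(=O)c1cc(CC=C(C)C)c(OC)cc1OCOC | intermediate
18 | ethyl 2-[4-methoxy-2-(methoxymethoxy)-5-(3-methylbut-2-en-1-yl)phenyl]prop-2-enoate | CCOC(=O)C(=C)c1cc(CC=C(C)C)c(OC)cc1OCOC | intermediate
19 | 2-[4-methoxy-2-(methoxymethoxy)-5-(3-methylbut-2-en-1-yl)phenyl]prop-2-enoic acid | OC(=O)C(=C)c1cc(CC=C(C)C)c(OC)cc1OCOC | intermediate
20 | 3,5-bis(methoxymethoxy)-4-(3-methylbut-2-en-1-yl)benzyne (triple bond between the future C4a and C8a) | COCOC1=CC#CC(OCOC)=C1CC=C(C)C | intermediate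
21 | cesium 3,5-bis(methoxymethoxy)-2-{2-[4-methoxy-2-(methoxymethoxy)-5-(3-methylbut-2-en-1-yl)phenyl]prop-2-enoyl}-4-(3-methylbut-2-en-1-yl)phenolate | [Cs+].[O-]c1cc(OCOC)c(CC=C(C)C)c(OCOC)c1C(=O)C(=C)c1cc(CC=C(C)C)c(OC)cc1OCOC | intermediate
22 | racemic 5,7-bis(methoxymethoxy)-3-[4-methoxy-2-(methoxymethoxy)-5-(3-methylbut-2-en-1-yl)phenyl]-6-(3-methylbut-2-en-1-yl)chroman-4-one | COCOc1cc2OCC(c3cc(CC=C(C)C)c(OC)cc3OCOC)C(=O)c2c(OCOC)c1CC=C(C)C | intermediate
23 | (3S,4S)-5,7-bis(methoxymethoxy)-3-[4-methoxy-2-(methoxymethoxy)-5-(3-methylbut-2-en-1-yl)phenyl]-6-(3-methylbut-2-en-1-yl)chroman-4-ol (cis) | COc1cc(OCOC)c([C@H]2COc3cc(OCOC)c(CC=C(C)C)c(OCOC)c3[C@H]2O)cc1CC=C(C)C | intermediate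
24 | (3S)-5,7-bis(methoxymethoxy)-3-[4-methoxy-2-(methoxymethoxy)-5-(3-methylbut-2-en-1-yl)phenyl]-6-(3-methylbut-2-en-1-yl)chroman-4-one | COc1cc(OCOC)c([C@H]2COc3cc(OCOC)c(CC=C(C)C)c(OCOC)c3C2=O)cc1CC=C(C)C | intermediate
25 | (3S)-5,7-dihydroxy-3-[2-hydroxy-4-methoxy-5-(3-methylbut-2-en-1-yl)phenyl]-6-(3-methylbut-2-en-1-yl)chroman-4-one | COc1cc(O)c([C@H]2COc3cc(O)c(CC=C(C)C)c(O)c3C2=O)cc1CC=C(C)C | target

**Step count and risks**

Total step count: 15. Longest linear sequence: 10 steps (steps 6 to 11, then 12 to 15).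

Steps most likely to fail:

Step 12. The C4a aryl anion may be protonated before the acyl group migrates, so that the sequence stops at the aryl ester. The 2-arylacrylate may oligomerise at 125 °C, and the phenoxide or the product enolate may be arylated by a second aryne. The fallback divides the cascade into known stages; it sets out from 10 and 19 and comes back at 22. Aryne generation at room temperature (CsF, MeCN) should give plain O-arylation of the acid to 3,5-bis(methoxymethoxy)-4-(3-methylbut-2-en-1-yl)phenyl 2-[4-methoxy-2-(methoxymethoxy)-5-(3-methylbut-2-en-1-yl)phenyl]prop-2-enoate F1; the same ester would also be available from phenol 6 and 19 by carbodiimide coupling. Ring A of this ester is symmetric and its para position is blocked, so photo-Fries rearrangement (300 nm, MeCN) can lead only to 1-[6-hydroxy-2,4-bis(methoxymethoxy)-3-(3-methylbut-2-en-1-yl)phenyl]-2-[4-methoxy-2-(methoxymethoxy)-5-(3-methylbut-2-en-1-yl)phenyl]prop-2-en-1-one F2. Brief treatment with NaOAc in EtOH should then close ring C by oxa-Michael addition to give 22.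

Step 13. Hydride transfer to the electron-rich carbonyl beside the C5 OMOM group may be slow, so that reduction and racemisation are mismatched and the cis-selectivity or the enantioselectivity suffers. The fallback sets the centre by enantioselective protonation instead of reduction; it sets out from 22 and comes back at 24, bypassing 23. O-Acylation of the potassium enolate (KHMDS, allyl chloroformate, THF, −78 °C) should give allyl 5,7-bis(methoxymethoxy)-3-[4-methoxy-2-(methoxymethoxy)-5-(3-methylbut-2-en-1-yl)phenyl]-6-(3-methylbut-2-en-1-yl)-2H-chromen-4-yl carbonate F3, in which C3 is planar. Decarboxylative asymmetric protonation (Pd2(dba)3, a t-Bu-PHOX ligand, Meldrum's acid, dioxane) would then deliver 24. The ligand antipode that gives the (S)-ketone would be chosen on a model isoflavanone.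

Step 15. Acid may enolise the ketone and erode the C3 configuration, and the C6 prenyl group may cyclise onto the freed C5 or C7 phenol. The fallback removes the acid step from the enantioenriched series; it sets out from 22 and comes back at 25. Acidic methanolysis at the racemic stage, run as mildly and as slowly as the prenyl groups require, would give racemic 5,7-dihydroxy-3-[2-hydroxy-4-methoxy-5-(3-methylbut-2-en-1-yl)phenyl]-6-(3-methylbut-2-en-1-yl)chroman-4-one F4. Excess NaH and allyl chloroformate should convert the three phenols and the ketone enolate into the tetrakis(allyl carbonate) allyl 5,7-bis(allyloxycarbonyloxy)-3-[2-(allyloxycarbonyloxy)-4-methoxy-5-(3-methylbut-2-en-1-yl)phenyl]-6-(3-methylbut-2-en-1-yl)-2H-chromen-4-yl carbonate F5. One neutral operation with Pd2(dba)3, a t-Bu-PHOX ligand and excess Meldrum's acid would then cleave the three aryl carbonates and set C3 by decarboxylative protonation of the enol carbonate, giving 25 directly.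

Further compounds
F1 | step 12 | 3,5-bis(methoxymethoxy)-4-(3-methylbut-2-en-1-yl)phenyl 2-[4-methoxy-2-(methoxymethoxy)-5-(3-methylbut-2-en-1-yl)phenyl]prop-2-enoate | C=C(C(=O)Oc1cc(OCOC)c(CC=C(C)C)c(OCOC)c1)c1cc(CC=C(C)C)c(OC)cc1OCOC
F2 | step 12 | 1-[6-hydroxy-2,4-bis(methoxymethoxy)-3-(3-methylbut-2-en-1-yl)phenyl]-2-[4-methoxy-2-(methoxymethoxy)-5-(3-methylbut-2-en-1-yl)phenyl]prop-2-en-1-one | Oc1cc(OCOC)c(CC=C(C)C)c(OCOC)c1C(=O)C(=C)c1cc(CC=C(C)C)c(OC)cc1OCOC
F3 | step 13 | allyl 5,7-bis(methoxymethoxy)-3-[4-methoxy-2-(methoxymethoxy)-5-(3-methylbut-2-en-1-yl)phenyl]-6-(3-methylbut-2-en-1-yl)-2H-chromen-4-yl carbonate | C=CCOC(=O)OC1=C(c2cc(CC=C(C)C)c(OC)cc2OCOC)COc2cc(OCOC)c(CC=C(C)C)c(OCOC)c12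
F4 | step 15 | racemic 5,7-dihydroxy-3-[2-hydroxy-4-methoxy-5-(3-methylbut-2-en-1-yl)phenyl]-6-(3-methylbut-2-en-1-yl)chroman-4-one | COc1cc(O)c(C2COc3cc(O)c(CC=C(C)C)c(O)c3C2=O)cc1CC=C(C)C
F5 | step 15 | allyl 5,7-bis(allyloxycarbonyloxy)-3-[2-(allyloxycarbonyloxy)-4-methoxy-5-(3-methylbut-2-en-1-yl)phenyl]-6-(3-methylbut-2-en-1-yl)-2H-chromen-4-yl carbonate | C=CCOC(=O)OC1=C(c2cc(CC=C(C)C)c(OC)cc2OC(=O)OCC=C)COc2cc(OC(=O)OCC=C)c(CC=C(C)C)c(OC(=O)OCC=C)c12
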